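## The problem

The target 23 is an isoflavone without a stereocentre, so the difficulty lies entirely in where the substituents sit and in what they tolerate. Ring A is a phloroglucinol (O1, O5, O7) that carries the 3-hydroxy-3-methylbutyl chain on C6, between the two free hydroxyls. Closing ring C onto a C-alkylated phloroglucinol can use either ortho oxygen and so gives 6- and 8-alkyl chromones; the regiochemistry therefore has to be fixed by construction. Ring B is a resorcinol whose prenyl group sits on C3', between both oxygens and next to the biaryl bond C3–C1'. The trisubstituted alkene excludes hydrogenation, thallium and other electrophilic oxidants late in the route. Strong acid would cyclise the prenyl group onto O2' or O4' and the tertiary alcohol onto O5 or O7 (chromans) or dehydrate it, and hot aqueous base opens ring C. The feature to exploit is that O1 is both the ring oxygen of ring C and the C8a oxygen of ring A. A 4-pyranone with the aryl group on C3 and a CH2 group on C8a is thus a masked triketide with O1 already in place, and a malonate can deliver C5, C6 and C7 with the chain already on C6, so that closing C4a–C5 can only give the 6-alkyl pattern.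

## Retrosynthesis

**Protecting groups (23 from 22).** The last cut removes the two aryl methoxymethyl ethers and the triethylsilyl ether of 22. The MOM groups on ring B are kept because they also direct the metalation that places the prenyl group. The tertiary alcohol is carried as a silyl ether because an aliphatic MOM ether would be the slowest acetal to cleave and would set the acid strength of the final step. O5 and O7 need no protection, since the ring closure delivers them free. The forward step must cleave three groups in mildly acidic methanol without ionising either side chain.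

**Ring A (22 from 19).** The C4a–C5 bond is cut and the ester lost from C6 is put back, which leads to the pyranonylacetyl malonate 19. Cutting ring C instead (O1–C8a and C4–C4a, or O1–C2) or the biaryl bond leaves a 6-alkylphloroglucinol whose two ortho oxygens must be told apart. The C4a–C5 cut removes this problem, because O1 and C8 are already distinct in the pyranone. The precursor has one ring fewer and an open-chain malonate in place of the tetrasubstituted ring A. The forward reaction asks that C4a of the dienolate 20 act as the nucleophile, that closure outrun cleavage of the C6–C7 bond, and that the spare ester of 21 leave with aromatisation.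

**C6–C7 (19 from 12 and 16).** The quaternary centre is made by acylation: the acid chloride 17 of acid 12 meets the magnesium enolate 18 of alkylmalonate 16. The neighbouring cut, C7–C8, would need a triester as acyl donor, whose tetrahedral adduct would expel the malonate anion rather than alkoxide. Alkylating an acylmalonate at C6 would suffer from O-alkylation. The two halves are of similar size. The forward step must give C-acylation with no alkoxide present, since 19 is cleaved by nucleophiles at C7.

**C7–C8 (12 from 10).** The carboxyl carbon is taken off C8, which leaves the 2-methylpyranone 10. Its lateral dienolate 11 is the same kind of anion the key step relies on, so this step also tests the acidity of that position early.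

**C3–C1' (10 from 9 and 7).** The biaryl bond is cut to triflate 9 and boronate 7. Building the pyranone onto an arylacetone would be longer, whereas 9 is one step from allomaltol 8. The forward coupling must tolerate a hindered ortho-alkoxy boronate and a base-sensitive pyranone triflate.

**Ring B (7 from 5, 2, 1 and 3).** The boron of 7 replaces the bromine of 5 (through aryllithium 6), and the bromine is already present in 4-bromoresorcinol 1. The prenyl group of 5 is attached at the one carbon of 2 that lies between the two MOM ethers (through aryllithium 4) with prenyl bromide 3. The metalation must spare the bromine.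

**Malonate (16 from 14 and 15; 14 from 13).** The chain is attached by alkylating dimethyl malonate 15 with the silyl-protected bromide 14, made in one step from 4-bromo-2-methylbutan-2-ol 13.

## Roads not taken

**Alternative 1:** oxidative 1,2-aryl shift of a chalcone. The cut is C3–C1' (made by migration of ring B) together with O1–C2. In the forward direction chalcone A1 would be treated with Tl(NO3)3 in methanol and trimethyl orthoformate; ring B moves from the beta to the alpha carbon, and pyridinium p-toluenesulfonate then closes ring C from the acetal to give isoflavone A2.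
- Merits: the sequence is a classical isoflavone synthesis, and the chalcone comes from a simple Claisen–Schmidt condensation.
- Weak points: the thallium salt attacks a prenyl alkene, so ring B must carry a bromine placeholder and the prenyl group has to be introduced afterwards by cross-coupling at a position flanked by two MOM ethers. The ring A half of A1 still needs the chain between two protected oxygens and the free hydroxyl on the far side, so the 6- versus 8-alkyl problem is only moved back into the acetophenone synthesis. Thallium waste and more steps after the key step add to this.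
- Comparison: this road is better in that every reaction type has precedent, whereas the chosen plan rests on one untested ring closure. Against that the chosen plan sets a prenyl group carried unchanged from the second step, regiochemistry fixed by construction, and a one-step end game.

**Alternative 2:** ring B built on the chromone by vinylketene benzannulation. Four ring B bonds are cut (C1'–C2', C2'–C3', C4'–C5', C5'–C6'). Wolff rearrangement of diazoketone A3 would give a vinylketene that adds to siloxyalkyne A4; ring opening of the cyclobutenone and six-electron closure would give isoflavone A5, with only the 2'-hydroxyl free.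
- Merits: the benzannulation has precedent as a reaction type, places the prenyl group between two differentiated oxygens with full regiocontrol, and needs neither acid nor base.
- Weak points: the step is spent on the easy ring, since ring B is available in three steps from 4-bromoresorcinol. The difficult part, a chromone with the chain on C6, must be made beforehand and is not helped by the key step. A3 has to be assembled on a chromone whose C2 is a Michael acceptor for diazoalkanes, and A4 is a sensitive ynol ether with a skipped enyne.
- Comparison: the precedent for its key step is better than for the chosen one. The chosen plan puts its one uncertain step where the regiochemical problem actually is.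

**Alternative 3:** aryne insertion builds ring C onto ring A. The cuts are O1–C8a and C4–C4a. CsF would release the aryne from silyl triflate A6; the enol oxygen of the formylated arylacetate A7 should add at C8a, the carbon remote from the C5 alkoxy group, and the C4a anion should then attack the ester to give the fully protected isoflavone A8.
- Merits: it is the most convergent of the four, with a shorter longest linear sequence than the chosen plan. A6 can be derived from a symmetrical ring A phenol, so its substitution pattern is secure, and the aryne regiochemistry follows from the inductive effect of the alkoxy group.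
- Weak points: beta-dicarbonyl compounds normally react with arynes through carbon (C-arylation or insertion into the C–C bond), so the required O-arylation followed by acyl transfer has to beat the usual pathway. The prenyl alkene of A7 can undergo an ene reaction with the aryne, and A6 itself takes several steps.
- Comparison: in convergence this road is better. The chosen plan sets against it a dienolate with only one possible intramolecular reaction partner and no intermolecular competitors.

Key step: step 10

## Route

Remark on the chemistry: the tertiary alcohol is carried as a triethylsilyl ether and not as a third MOM ether; the bonds formed and the ring closed in the key step are unchanged. Allomaltol 8 and 4-bromo-2-methylbutan-2-ol 13 are taken as purchasable, and lithium amides, n-BuLi and iPrMgCl are used as purchased reagents.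

Step 1
Reactants: 1 4-bromobenzene-1,3-diol (4-bromoresorcinol)
Product: 2 1-bromo-2,4-bis(methoxymethoxy)benzene
Conditions: MOMCl (2.5 equiv), iPr2NEt (3 equiv), CH2Cl2, 0 → 23 °C
Reagents that add atoms: chloromethyl methyl ether, COCCl
Why: Standard O-alkylation of both phenols to MOM ethers, which later serve as directing groups and survive all basic and organometallic steps.

Step 2
Reactants: 2 1-bromo-2,4-bis(methoxymethoxy)benzene; 3 1-bromo-3-methylbut-2-ene (prenyl bromide)
Product: 5 1-bromo-2,4-bis(methoxymethoxy)-3-(3-methylbut-2-enyl)benzene, via aryllithium 4 (not isolated)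
Conditions: lithium 2,2,6,6-tetramethylpiperidide (1.1 equiv), THF, −78 °C; then CuI (10 mol %), 3 (1.3 equiv), −78 → 0 °C
Reagents that add atoms: none
Why: Directed ortho-metalation at the proton between the two MOM ethers, which is the most acidic and doubly coordinated; a lithium amide is used so that the bromine is not exchanged. The aryllithium is then allylated at the primary carbon of 3, because the tertiary terminus is out of reach for a nucleophile with two ortho substituents.

Step 3
Reactants: 5 1-bromo-2,4-bis(methoxymethoxy)-3-(3-methylbut-2-enyl)benzene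
Product: 7 2-[2,4-bis(methoxymethoxy)-3-(3-methylbut-2-enyl)phenyl]-4,4,5,5-tetramethyl-1,3,2-dioxaborolane, via aryllithium 6 (not isolated)
Conditions: n-BuLi (1.05 equiv), THF, −78 °C; then 2-isopropoxy-4,4,5,5-tetramethyl-1,3,2-dioxaborolane, −78 → 23 °C; aq NH4Cl
Reagents that add atoms: 2-isopropoxy-4,4,5,5-tetramethyl-1,3,2-dioxaborolane, CC(C)OB1OC(C)(C)C(C)(C)O1
Why: Bromine–lithium exchange is far faster at −78 °C than deprotonation of the allylic-benzylic CH2, and the aryllithium is trapped by the borate to give a pinacol boronate that resists protodeboronation better than the free acid.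

Step 4
Reactants: 8 5-hydroxy-2-methyl-4H-pyran-4-one (allomaltol)
Product: 9 6-methyl-4-oxo-4H-pyran-3-yl trifluoromethanesulfonate
Conditions: Tf2O (1.1 equiv), pyridine (2 equiv), CH2Cl2, −20 → 0 °C
Reagents that add atoms: trifluoromethanesulfonic anhydride, O=S(=O)(OS(=O)(=O)C(F)(F)F)C(F)(F)F
Why: O-sulfonylation of the enolic 5-hydroxyl, a standard activation of 3-hydroxy-4-pyranones for cross-coupling.

Step 5
Reactants: 9 6-methyl-4-oxo-4H-pyran-3-yl trifluoromethanesulfonate; 7 2-[2,4-bis(methoxymethoxy)-3-(3-methylbut-2-enyl)phenyl]-4,4,5,5-tetramethyl-1,3,2-dioxaborolane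
Product: 10 5-[2,4-bis(methoxymethoxy)-3-(3-methylbut-2-enyl)phenyl]-2-methyl-4H-pyran-4-one
Conditions: Pd(OAc)2 (5 mol %), SPhos (10 mol %), K3PO4 (2 equiv), toluene/H2O 10:1, 70 °C
Reagents that add atoms: none
Why: Suzuki–Miyaura coupling of a pyranone triflate with an aryl boronate forms C3–C1'; the biaryl phosphine handles the ortho-alkoxy boronate and the mild phosphate base spares the pyranone ring and the triflate.

Step 6
Reactants: 10 5-[2,4-bis(methoxymethoxy)-3-(3-methylbut-2-enyl)phenyl]-2-methyl-4H-pyran-4-one
Product: 12 2-{5-[2,4-bis(methoxymethoxy)-3-(3-methylbut-2-enyl)phenyl]-4-oxo-4H-pyran-2-yl}acetic acid, via lithium dienolate 11 (not isolated)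
Conditions: LiN(SiMe3)2 (2.2 equiv), THF, −78 °C; CO2 (gas), −78 → −20 °C; 1 M HCl to pH 3, 0 °C
Reagents that add atoms: carbon dioxide, O=C=O
Why: Lateral (vinylogous) deprotonation of the 2-methyl group of a 4-pyranone by a lithium amide and carboxylation of the dienolate at the exocyclic carbon form C7–C8; the excess base allows for the more acidic CH2 of the carboxylate. The acid is a vinylogous beta-keto acid, so it is kept cold and used at once.

Step 7
Reactants: 13 4-bromo-2-methylbutan-2-ol
Product: 14 [(4-bromo-2-methylbutan-2-yl)oxy]triethylsilane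
Conditions: Et3SiOTf (1.2 equiv), 2,6-lutidine (1.5 equiv), CH2Cl2, −78 → 0 °C
Reagents that add atoms: triethylsilyl trifluoromethanesulfonate, CC[Si](CC)(CC)OS(=O)(=O)C(F)(F)F
Why: Silylation of a tertiary alcohol with a silyl triflate and a hindered pyridine base; the ether prevents lactonisation onto the malonate esters later.

Step 8
Reactants: 14 [(4-bromo-2-methylbutan-2-yl)oxy]triethylsilane; 15 dimethyl propanedioate (dimethyl malonate)
Product: 16 dimethyl 2-[3-methyl-3-(triethylsilyloxy)butyl]propanedioate
Conditions: 15 (2 equiv), NaH (1.2 equiv), THF/DMF, 0 °C; then 14, NaI (10 mol %), 60 °C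
Reagents that add atoms: none
Why: Malonic ester alkylation (SN2 at the primary bromide); the excess of malonate suppresses dialkylation.

Step 9
Reactants: 12 2-{5-[2,4-bis(methoxymethoxy)-3-(3-methylbut-2-enyl)phenyl]-4-oxo-4H-pyran-2-yl}acetic acid; 16 dimethyl 2-[3-methyl-3-(triethylsilyloxy)butyl]propanedioate
Product: 19 dimethyl 2-{2-[5-(2,4-bis(methoxymethoxy)-3-(3-methylbut-2-enyl)phenyl)-4-oxo-4H-pyran-2-yl]acetyl}-2-[3-methyl-3-(triethylsilyloxy)butyl]propanedioate, via acid chloride 17 (not isolated), via chloromagnesium enolate 18 (not isolated)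
Conditions: 12, 1-chloro-N,N,2-trimethylprop-1-en-1-amine (1.1 equiv), CH2Cl2, 0 °C; separately 16 (2.2 equiv), iPrMgCl (2.2 equiv), THF, 0 °C; combine at −40 → 0 °C; aq NH4Cl
Reagents that add atoms: none
Why: C-acylation of the magnesium enolate of an alkylmalonate by an acid chloride forms C6–C7 and the quaternary centre. The chloride is made under neutral conditions that spare the MOM ethers, the magnesium chelate favours C- over O-acylation, and the second equivalent of enolate takes up the acidic C8 proton of 19 (or traps the ketene from 17 to the same product); no alkoxide is present that could cleave the acylmalonate.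

Step 10
Reactants: 19 dimethyl 2-{2-[5-(2,4-bis(methoxymethoxy)-3-(3-methylbut-2-enyl)phenyl)-4-oxo-4H-pyran-2-yl]acetyl}-2-[3-methyl-3-(triethylsilyloxy)butyl]propanedioate
Product: 22 3-[2,4-bis(methoxymethoxy)-3-(3-methylbut-2-enyl)phenyl]-5,7-dihydroxy-6-[3-methyl-3-(triethylsilyloxy)butyl]chromen-4-one, via lithium dienolate 20 (not isolated), via cyclised keto ester 21 (not isolated)
Conditions: LiN(SiMe3)2 (2.5 equiv), THF, −78 → 23 °C; then MeOH (10 equiv), 23 °C; aq NH4Cl
Reagents that add atoms: none
Why: Proposed new method: LiN(SiMe3)2 removes a C8 proton of 19 to give dienolate 20, whose charge runs through C8a to C4a and into the pyranone carbonyl; C4a adds to one of the two equivalent methyl esters and methoxide leaves, which forms C4a–C5 and closes ring A in a 6-(enolendo)-exo-trig Claisen (Dieckmann-type) condensation. This is the only closure open to 20, because attack through C8 or through the enolate oxygen would give a four-membered ring and attack through the pyranone oxygen an eight-membered one. A second equivalent of base removes the doubly activated C4a proton to give the enolate of 21, and the lithium methoxide set free, helped by the methanol added at the end, attacks the ester on the quaternary C6, which departs as dimethyl carbonate because the leaving group is the aromatic 5,7-diphenoxide of 22. The closest known reaction type is the base-induced Claisen cyclisation of 3,5,7-triketo esters to acylphloroglucinols, taken together with the known gamma-deprotonation of 2-alkyl-4-pyranones by lithium amides; new is the use of the pyranone carbon C4a as the acyl acceptor. No stereocentre is formed. The selectivity needed is ring closure ahead of retro-Claisen cleavage of C6–C7: the amide base is not nucleophilic, C7 is masked as its enolate from the first moment, and the quaternary C6 cannot be deprotonated, so both esters stay electrophilic. The 6-alkyl pattern is not a matter of selectivity, since O1 and C8 are fixed in the pyranone before ring A exists.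

Step 11
Reactants: 22 3-[2,4-bis(methoxymethoxy)-3-(3-methylbut-2-enyl)phenyl]-5,7-dihydroxy-6-[3-methyl-3-(triethylsilyloxy)butyl]chromen-4-one
Product: 23 3-[2,4-dihydroxy-3-(3-methylbut-2-enyl)phenyl]-5,7-dihydroxy-6-(3-hydroxy-3-methylbutyl)chromen-4-one
Conditions: HCl (1 M), MeOH, 23 °C
Reagents that add atoms: none
Why: Acid-catalysed acetal exchange removes the two aryl MOM ethers and methanolysis removes the silyl ether, which leaves first. At ambient temperature in dilute methanolic acid neither the prenyl group nor the tertiary alcohol should ionise, so no chroman should form on either ring.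

## Compound list

1 | 4-bromobenzene-1,3-diol (4-bromoresorcinol) | Oc1ccc(Br)c(O)c1 | starting material
2 | 1-bromo-2,4-bis(methoxymethoxy)benzene | COCOc1ccc(Br)c(OCOC)c1 | intermediate
3 | 1-bromo-3-methylbut-2-ene (prenyl bromide) | CC(C)=CCBr | starting material
4 | [3-bromo-2,6-bis(methoxymethoxy)phenyl]lithium | [Li]c1c(OCOC)ccc(Br)c1OCOC | intermediate
5 | 1-bromo-2,4-bis(methoxymethoxy)-3-(3-methylbut-2-enyl)benzene | COCOc1ccc(Br)c(OCOC)c1CC=C(C)C | intermediate
6 | [2,4-bis(methoxymethoxy)-3-(3-methylbut-2-enyl)phenyl]lithium | [Li]c1ccc(OCOC)c(CC=C(C)C)c1OCOC | intermediate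
7 | 2-[2,4-bis(methoxymethoxy)-3-(3-methylbut-2-enyl)phenyl]-4,4,5,5-tetramethyl-1,3,2-dioxaborolane | CC(C)=CCc1c(OCOC)ccc(B2OC(C)(C)C(C)(C)O2)c1OCOC | intermediate
8 | 5-hydroxy-2-methyl-4H-pyran-4-one (allomaltol) | Cc1cc(=O)c(O)co1 | starting material
9 | 6-methyl-4-oxo-4H-pyran-3-yl trifluoromethanesulfonate | Cc1cc(=O)c(OS(=O)(=O)C(F)(F)F)co1 | intermediate
10 | 5-[2,4-bis(methoxymethoxy)-3-(3-methylbut-2-enyl)phenyl]-2-methyl-4H-pyran-4-one | Cc1cc(=O)c(-c2ccc(OCOC)c(CC=C(C)C)c2OCOC)co1 | intermediate
11 | lithium 3-[2,4-bis(methoxymethoxy)-3-(3-methylbut-2-enyl)phenyl]-6-methylidene-6H-pyran-4-olate (lateral dienolate of 10) | C=C1C=C(O[Li])C(-c2ccc(OCOC)c(CC=C(C)C)c2OCOC)=CO1 | intermediate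
12 | 2-{5-[2,4-bis(methoxymethoxy)-3-(3-methylbut-2-enyl)phenyl]-4-oxo-4H-pyran-2-yl}acetic acid | OC(=O)Cc1cc(=O)c(-c2ccc(OCOC)c(CC=C(C)C)c2OCOC)co1 | intermediate
13 | 4-bromo-2-methylbutan-2-ol | CC(C)(O)CCBr | starting material
14 | [(4-bromo-2-methylbutan-2-yl)oxy]triethylsilane | CC[Si](CC)(CC)OC(C)(C)CCBr | intermediate
15 | dimethyl propanedioate (dimethyl malonate) | COC(=O)CC(=O)OC | starting material
16 | dimethyl 2-[3-methyl-3-(triethylsilyloxy)butyl]propanedioate | COC(=O)C(CCC(C)(C)O[Si](CC)(CC)CC)C(=O)OC | intermediate
17 | 2-{5-[2,4-bis(methoxymethoxy)-3-(3-methylbut-2-enyl)phenyl]-4-oxo-4H-pyran-2-yl}acetyl chloride | O=C(Cl)Cc1cc(=O)c(-c2ccc(OCOC)c(CC=C(C)C)c2OCOC)co1 | intermediate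
18 | chloromagnesium enolate of 16 | COC(=O)C(CCC(C)(C)O[Si](CC)(CC)CC)=C(OC)O[Mg]Cl | intermediate
19 | dimethyl 2-{2-[5-(2,4-bis(methoxymethoxy)-3-(3-methylbut-2-enyl)phenyl)-4-oxo-4H-pyran-2-yl]acetyl}-2-[3-methyl-3-(triethylsilyloxy)butyl]propanedioate | COC(=O)C(CCC(C)(C)O[Si](CC)(CC)CC)(C(=O)OC)C(=O)Cc1cc(=O)c(-c2ccc(OCOC)c(CC=C(C)C)c2OCOC)co1 | intermediate
20 | lithium dienolate of 19 (C7 O-lithium enolate, drawn in the geometry that can close) | COC(=O)C(CCC(C)(C)O[Si](CC)(CC)CC)(C(=O)OC)/C(O[Li])=C\c1cc(=O)c(-c2ccc(OCOC)c(CC=C(C)C)c2OCOC)co1 | intermediate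
21 | methyl 3-[2,4-bis(methoxymethoxy)-3-(3-methylbut-2-enyl)phenyl]-5-hydroxy-6-[3-methyl-3-(triethylsilyloxy)butyl]-4,7-dioxo-6,7-dihydro-4H-chromene-6-carboxylate (present as its lithium enolate) | COC(=O)C1(CCC(C)(C)O[Si](CC)(CC)CC)C(=O)C=C2OC=C(c3ccc(OCOC)c(CC=C(C)C)c3OCOC)C(=O)C2=C1O | intermediate
22 | 3-[2,4-bis(methoxymethoxy)-3-(3-methylbut-2-enyl)phenyl]-5,7-dihydroxy-6-[3-methyl-3-(triethylsilyloxy)butyl]chromen-4-one | COCOc1ccc(-c2coc3cc(O)c(CCC(C)(C)O[Si](CC)(CC)CC)c(O)c3c2=O)c(OCOC)c1CC=C(C)C | intermediate
23 | 3-[2,4-dihydroxy-3-(3-methylbut-2-enyl)phenyl]-5,7-dihydroxy-6-(3-hydroxy-3-methylbutyl)chromen-4-one | CC(C)=CCc1c(O)ccc(-c2coc3cc(O)c(CCC(C)(C)O)c(O)c3c2=O)c1O | target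

## Step count and risks

Total: 11 steps. Longest linear sequence: 8 steps (1, 2, 3, 5, 6, 9, 10, 11, from 4-bromoresorcinol); the pyranone branch (step 4) and the malonate branch (steps 7 and 8) join at steps 5 and 9.

**Step 10 (key step, proposed new method).** The stabilised dienolate may be too weak a carbon nucleophile at C4a. On warming, intermolecular condensation or cleavage of the C6–C7 bond by liberated methoxide could then overtake ring closure. The spare ester may also be lost incompletely. The fallback uses only known reaction types, sets out from silyl ether 14 and boronate 7, and returns at the target 23: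
- 3,5-Bis(methoxymethoxy)phenol F1, a known compound obtained by partial MOM protection of the parent triphenol, is lithiated as its phenoxide between the two MOM ethers (n-BuLi, TMEDA, THF) and alkylated with 14. This gives the symmetrical 3,5-bis(methoxymethoxy)-4-[3-methyl-3-(triethylsilyloxy)butyl]phenol F2.
- A second directed lithiation, which can only occur at one of the two equivalent positions next to the free oxygen, and acylation with N-methoxy-N-methylacetamide give 1-{2-hydroxy-4,6-bis(methoxymethoxy)-5-[3-methyl-3-(triethylsilyloxy)butyl]phenyl}ethanone F3. Its free hydroxyl, the future O1, lies away from the chain by symmetry.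
- N,N-Dimethylformamide dimethyl acetal converts F3 into the enaminone (E)-3-(dimethylamino)-1-{2-hydroxy-4,6-bis(methoxymethoxy)-5-[3-methyl-3-(triethylsilyloxy)butyl]phenyl}prop-2-en-1-one F4.
- Iodine with pyridine closes ring C to 3-iodo-5,7-bis(methoxymethoxy)-6-[3-methyl-3-(triethylsilyloxy)butyl]chromen-4-one F5.
- Suzuki–Miyaura coupling of F5 with 7 gives 3-[2,4-bis(methoxymethoxy)-3-(3-methylbut-2-enyl)phenyl]-5,7-bis(methoxymethoxy)-6-[3-methyl-3-(triethylsilyloxy)butyl]chromen-4-one F6, and methanolic HCl as in step 11 gives 23.

**Step 9.** The acid chloride can lose HCl to a ketene that oligomerises before the hindered enolate captures it, and acid 12 can decarboxylate before activation. O-acylation and cleavage of the acylmalonate on work-up are lesser risks. The fallback forms C7–C8 instead of C6–C7; it sets out from pyranone 10 and malonate 16, returns at 19, and also bypasses acid 12: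
- Malonate 16 is hydroxymethylated with aqueous formaldehyde and KHCO3 to dimethyl 2-(hydroxymethyl)-2-[3-methyl-3-(triethylsilyloxy)butyl]propanedioate F7.
- F7 is oxidised with the periodinane 1,1,1-triacetoxy-1,1-dihydro-1,2-benziodoxol-3(1H)-one (DMP) to dimethyl 2-formyl-2-[3-methyl-3-(triethylsilyloxy)butyl]propanedioate F8.
- The lateral dienolate 11, made from 10 as in step 6, adds to F8 at −78 °C with a cold acetic acid quench to give the racemic aldol dimethyl 2-{2-[5-(2,4-bis(methoxymethoxy)-3-(3-methylbut-2-enyl)phenyl)-4-oxo-4H-pyran-2-yl]-1-hydroxyethyl}-2-[3-methyl-3-(triethylsilyloxy)butyl]propanedioate F9.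
- DMP oxidation of F9 gives 19.

**Step 2.** Deprotonation next to bromine, followed by benzyne formation or bromine migration, may compete with metalation between the MOM ethers, and some allylation at the tertiary terminus is possible. The fallback places the prenyl group before any halogen is present; it sets out from prenyl bromide 3 and returns at aryllithium 6, hence at boronate 7:
- 1,3-Bis(methoxymethoxy)benzene F10, the bis-MOM ether of the parent diphenol, is lithiated between the MOM ethers with n-BuLi and allylated with 3 (CuI catalysis) to 1,3-bis(methoxymethoxy)-2-(3-methylbut-2-enyl)benzene F11.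
- A second MOM-directed lithiation of F11 (n-BuLi, TMEDA) gives 6, which is borylated as in step 3.

**Step 5.** Protodeboronation of the electron-rich ortho-alkoxy boronate and attack of aqueous base at the sulfur of the pyranone triflate may lower conversion. The fallback is a base-free Negishi coupling that sets out from bromide 5 and triflate 9 and returns at 10: aryllithium 6, made as in step 3, is transmetalated with ZnCl2 to [2,4-bis(methoxymethoxy)-3-(3-methylbut-2-enyl)phenyl]zinc chloride F12, which is coupled with 9 under Pd(PPh3)4 in THF.

## Further compounds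

F1 | step 10 | 3,5-bis(methoxymethoxy)phenol | COCOc1cc(O)cc(OCOC)c1
F2 | step 10 | 3,5-bis(methoxymethoxy)-4-[3-methyl-3-(triethylsilyloxy)butyl]phenol | COCOc1cc(O)cc(OCOC)c1CCC(C)(C)O[Si](CC)(CC)CC
F3 | step 10 | 1-{2-hydroxy-4,6-bis(methoxymethoxy)-5-[3-methyl-3-(triethylsilyloxy)butyl]phenyl}ethanone | CC(=O)c1c(O)cc(OCOC)c(CCC(C)(C)O[Si](CC)(CC)CC)c1OCOC
F4 | step 10 | (E)-3-(dimethylamino)-1-{2-hydroxy-4,6-bis(methoxymethoxy)-5-[3-methyl-3-(triethylsilyloxy)butyl]phenyl}prop-2-en-1-one | CN(C)/C=C/C(=O)c1c(O)cc(OCOC)c(CCC(C)(C)O[Si](CC)(CC)CC)c1OCOC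
F5 | step 10 | 3-iodo-5,7-bis(methoxymethoxy)-6-[3-methyl-3-(triethylsilyloxy)butyl]chromen-4-one | COCOc1cc2occ(I)c(=O)c2c(OCOC)c1CCC(C)(C)O[Si](CC)(CC)CC
F6 | step 10 | 3-[2,4-bis(methoxymethoxy)-3-(3-methylbut-2-enyl)phenyl]-5,7-bis(methoxymethoxy)-6-[3-methyl-3-(triethylsilyloxy)butyl]chromen-4-one | COCOc1ccc(-c2coc3cc(OCOC)c(CCC(C)(C)O[Si](CC)(CC)CC)c(OCOC)c3c2=O)c(OCOC)c1CC=C(C)C
F7 | step 9 | dimethyl 2-(hydroxymethyl)-2-[3-methyl-3-(triethylsilyloxy)butyl]propanedioate | COC(=O)C(CO)(CCC(C)(C)O[Si](CC)(CC)CC)C(=O)OC
F8 | step 9 | dimethyl 2-formyl-2-[3-methyl-3-(triethylsilyloxy)butyl]propanedioate | COC(=O)C(C=O)(CCC(C)(C)O[Si](CC)(CC)CC)C(=O)OC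
F9 | step 9 | dimethyl 2-{2-[5-(2,4-bis(methoxymethoxy)-3-(3-methylbut-2-enyl)phenyl)-4-oxo-4H-pyran-2-yl]-1-hydroxyethyl}-2-[3-methyl-3-(triethylsilyloxy)butyl]propanedioate (racemic) | COC(=O)C(CCC(C)(C)O[Si](CC)(CC)CC)(C(=O)OC)C(O)Cc1cc(=O)c(-c2ccc(OCOC)c(CC=C(C)C)c2OCOC)co1
F10 | step 2 | 1,3-bis(methoxymethoxy)benzene | COCOc1cccc(OCOC)c1
F11 | step 2 | 1,3-bis(methoxymethoxy)-2-(3-methylbut-2-enyl)benzene | COCOc1cccc(OCOC)c1CC=C(C)C
F12 | step 5 | [2,4-bis(methoxymethoxy)-3-(3-methylbut-2-enyl)phenyl]zinc chloride | Cl[Zn]c1ccc(OCOC)c(CC=C(C)C)c1OCOC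
A1 | alternative 1 | (E)-3-[3-bromo-2,4-bis(methoxymethoxy)phenyl]-1-[2-hydroxy-5-(3-hydroxy-3-methylbutyl)-4,6-bis(methoxymethoxy)phenyl]prop-2-en-1-one | COCOc1ccc(/C=C/C(=O)c2c(O)cc(OCOC)c(CCC(C)(C)O)c2OCOC)c(OCOC)c1Br
A2 | alternative 1 | 3-[3-bromo-2,4-bis(methoxymethoxy)phenyl]-6-(3-hydroxy-3-methylbutyl)-5,7-bis(methoxymethoxy)chromen-4-one | COCOc1ccc(-c2coc3cc(OCOC)c(CCC(C)(C)O)c(OCOC)c3c2=O)c(OCOC)c1Br
A3 | alternative 2 | (E)-1-diazo-4-{5,7-bis(methoxymethoxy)-6-[3-(methoxymethoxy)-3-methylbutyl]-4-oxochromen-3-yl}but-3-en-2-one | [N-]=[N+]=CC(=O)/C=C/c1coc2cc(OCOC)c(CCC(C)(C)OCOC)c(OCOC)c2c1=O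
A4 | alternative 2 | triisopropyl[(5-methylhex-4-en-1-yn-1-yl)oxy]silane | CC(C)=CCC#CO[Si](C(C)C)(C(C)C)C(C)C
A5 | alternative 2 | 3-[2-hydroxy-3-(3-methylbut-2-enyl)-4-(triisopropylsilyloxy)phenyl]-6-[3-(methoxymethoxy)-3-methylbutyl]-5,7-bis(methoxymethoxy)chromen-4-one | CC(C)=CCc1c(O[Si](C(C)C)(C(C)C)C(C)C)ccc(-c2coc3cc(OCOC)c(CCC(C)(C)OCOC)c(OCOC)c3c2=O)c1O
A6 | alternative 3 | 3,5-bis(methoxymethoxy)-4-[3-(methoxymethoxy)-3-methylbutyl]-2-(trimethylsilyl)phenyl trifluoromethanesulfonate | COCOc1cc(OS(=O)(=O)C(F)(F)F)c([Si](C)(C)C)c(OCOC)c1CCC(C)(C)OCOC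
A7 | alternative 3 | methyl 2-[2,4-bis(methoxymethoxy)-3-(3-methylbut-2-enyl)phenyl]-3-hydroxyprop-2-enoate | COC(=O)C(=CO)c1ccc(OCOC)c(CC=C(C)C)c1OCOC
A8 | alternative 3 | 3-[2,4-bis(methoxymethoxy)-3-(3-methylbut-2-enyl)phenyl]-6-[3-(methoxymethoxy)-3-methylbutyl]-5,7-bis(methoxymethoxy)chromen-4-one | COCOc1ccc(-c2coc3cc(OCOC)c(CCC(C)(C)OCOC)c(OCOC)c3c2=O)c(OCOC)c1CC=C(C)C
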